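The runs come from a simulation with constants of no real substance; the scatter is artificial.

Count turnovers of the catalyst, not half-lives of the substrate. Thursday's readings are the early part of the very flask in question.

the same everywhere: substrate 0.052 M; free catalyst 4.5 mol%
- Thursday's: reagent 1.8 equiv (in portions, 3); the very flask that is asked about, followed so far; portions every 2.0 min
- flask: reagent 1.80 equiv (in portions, 3); the portions of reagent follow each other after 2.0 min, the first at the start; time 50 min

Thursday's run (percent of the substrate charged)

| time / min | substrate / % | product / % |
|---|---|---|
| 1.33 | 94.7 | 1.5 |
| 2.00 | 95.0 | 1.7 |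
| 3.00 | 94.5 | 2.2 |
| 4.00 | 92.5 | 3.4 |
| 6.00 | 89.6 | 6.4 |
| 10.0 | 83.2 | 11.0 |
| 15.0 | 78.1 | 18.7 |

(readings scatter by 1 percentage point)



- concentration of substrate at 50 min, in M
- concentration of product at 50 min, in M
- concentration of reagent at 50 min, in M

I turn the question round and ask what product at the full charge by 50 min would require. With one substrate per cycle, each catalyst charged has to complete 22.2 cycles. Nearly all of that count still lies ahead in the 46.0 min after the last portion at 4.00 min, so a cycle may take about 2.07 min.

From 4.00 min to 15.0 min, Thursday's product climbs by 15 percentage points, with a scatter of 1 point on each reading. That gives 3.24 min as the turnover time, the minutes per cycle for each catalyst charged, the reciprocal of an apparent kcat. This reading is longer than the time allowed, by a factor of 1.57, so I expect this flask to fall short.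

If the pace holds, 14.2 further cycles bring product to 67.4% of the charge, or 0.0350 M. The forecast, noting that “the catalyst looks nearly saturated”, gives 0.0234 M substrate, 0.0265 M product and 0.0665 M reagent, and its product is lower than mine.

The flask gives 0.0168 M substrate, 0.0335 M product and 0.0586 M reagent.

    reagent + catalyst intermediate A → catalyst intermediate B (k = 42.0 /M/min)
    catalyst intermediate C → by-product + catalyst intermediate D (k = 1.90 /min)
    catalyst intermediate B ⇌ catalyst intermediate C (K = 1.50, k = 1.30 /min)
    catalyst intermediate D → free catalyst + product (k = 1.10 /min)
    substrate + free catalyst ⇌ catalyst intermediate A (K = 410 /M, k = 67.0 /M/min)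

The flask's product, 64.3% of the charge, lies below my 67.4% and above the forecast. The same turnover time, applied to the neighbour flask with 2.7 mol% free catalyst and with the product at 4.00 min scaled by the loading, gives 40.4% product, and that neighbour stands at 40.3% at 50 min. This flask is not at rest at 50 min, with free catalyst at 24.0% of its charge. By 500 min it has moved to 0 M substrate, 0.0520 M product and 0.0416 M reagent.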